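**Plan**
- Retrosynthesis: after unmasking the pyrrole N–H, the only skeletal cut is the C3–C1' bond between the pyrrole ring and the tricosyl chain.
- Enabling feature: the chain on C3 has 23 carbons, one fewer than lignoceric (C24) acid, so C1' can arrive as the primary radical left when that acid loses its carboxyl carbon. C3 lies next to the C2 formyl group, which activates a C3–Br bond toward nickel insertion.
- Forward order: the acid is converted to its N-hydroxyphthalimide ester (step 1), the bromopyrrole aldehyde is N-Boc protected (step 2), nickel joins the chain to C3 with loss of carbon dioxide (step 3), and the carbamate is removed (step 4).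
- Rings and stereochemistry: the pyrrole is bought intact and no ring is formed; the target has no stereocentre, so nothing needs to be controlled.

Key step: step 3

Remark: 3-bromo-1H-pyrrole-2-carbaldehyde is taken as a catalogue building block.

**Step 1**
Reactants: 1 tetracosanoic acid (lignoceric acid); 2 N-hydroxyphthalimide
Product: 3 1,3-dioxoisoindolin-2-yl tetracosanoate
Conditions: N,N'-diisopropylcarbodiimide (1.1 equiv), DMAP (cat.), CH2Cl2/THF, 0 °C to rt
Reagents that add atoms: N-hydroxyphthalimide (2), ON1C(=O)c2ccccc2C1=O
Why: Steglich-type carbodiimide esterification, in which the DMAP-activated O-acylisourea of the acid is intercepted by the N-hydroxy imide, and the saturated chain offers no competing functionality.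

**Step 2**
Reactants: 4 3-bromo-1H-pyrrole-2-carbaldehyde; 5 di-tert-butyl dicarbonate
Product: 6 tert-butyl 3-bromo-2-formyl-1H-pyrrole-1-carboxylate
Conditions: Boc2O (1.2 equiv), DMAP (10 mol%), MeCN, rt
Reagents that add atoms: di-tert-butyl dicarbonate (5), CC(C)(C)OC(=O)OC(=O)OC(C)(C)C
Why: DMAP-catalysed N-acylation (carbamate protection) of a pyrrole N–H made acidic by the 2-formyl group, a standard reaction of pyrrole-2-carbaldehydes that leaves the aldehyde and the C–Br bond untouched.

**Step 3**
Reactants: 3 1,3-dioxoisoindolin-2-yl tetracosanoate; 6 tert-butyl 3-bromo-2-formyl-1H-pyrrole-1-carboxylate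
Product: 7 tert-butyl 2-formyl-3-tricosyl-1H-pyrrole-1-carboxylate
Conditions: NiBr2(dme) (10 mol%), 4,4'-di-tert-butyl-2,2'-bipyridine (10 mol%), Zn powder (2 equiv), 3 (1.5 equiv, added in portions), DMA/THF, 25–40 °C
Reagents that add atoms: none
Why: Zinc reduces the divalent nickel precatalyst to a zerovalent nickel bipyridine complex, which inserts into the C3–Br bond of 6 (made electron-poor by the neighbouring formyl group and the N-carbamate) to give a divalent aryl nickel bromide. Single-electron transfer to ester 3 breaks its N–O bond, expels phthalimide anion and carbon dioxide and leaves the primary tricosyl radical; the aryl nickel species captures it, the resulting trivalent aryl(alkyl)nickel reductively eliminates the C3–C1' bond, and zinc returns the monovalent nickel to the cycle. The closest known reaction type is the nickel-catalysed decarboxylative reductive cross-electrophile coupling of N-hydroxyphthalimide esters with aryl and heteroaryl halides, applied here to a fatty-acid ester and an electron-poor bromopyrrole. No ring closes and no stereocentre is created, so only site, cross and chemoselectivity are required. The bromine fixes the site at C3; cross-selectivity over bipyrrole and hexatetracontane follows because the bromide is activated by two-electron insertion and the ester by one-electron reduction; the formyl and Boc groups should survive because no carbanion or strong base is present at this temperature.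

**Step 4**
Reactants: 7 tert-butyl 2-formyl-3-tricosyl-1H-pyrrole-1-carboxylate
Product: 8 3-tricosyl-1H-pyrrole-2-carbaldehyde (CNP0296937.0)
Conditions: K2CO3 (cat.), MeOH/THF, rt
Reagents that add atoms: none
Why: Carbamate methanolysis (nucleophilic acyl substitution) is easy here because the 2-formylpyrrolide is a good leaving group, the aldehyde has no enolisable α-hydrogen, and THF keeps the waxy substrate in solution.

**Compound list**
1 | tetracosanoic acid (lignoceric acid) | CCCCCCCCCCCCCCCCCCCCCCCC(=O)O | starting material
2 | N-hydroxyphthalimide | ON1C(=O)c2ccccc2C1=O | starting material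
3 | 1,3-dioxoisoindolin-2-yl tetracosanoate | CCCCCCCCCCCCCCCCCCCCCCCC(=O)ON1C(=O)c2ccccc2C1=O | intermediate
4 | 3-bromo-1H-pyrrole-2-carbaldehyde | O=Cc1[nH]ccc1Br | starting material
5 | di-tert-butyl dicarbonate | CC(C)(C)OC(=O)OC(=O)OC(C)(C)C | starting material
6 | tert-butyl 3-bromo-2-formyl-1H-pyrrole-1-carboxylate | O=Cc1c(Br)ccn1C(=O)OC(C)(C)C | intermediate
7 | tert-butyl 2-formyl-3-tricosyl-1H-pyrrole-1-carboxylate | CCCCCCCCCCCCCCCCCCCCCCCc1ccn(C(=O)OC(C)(C)C)c1C=O | intermediate
8 | 3-tricosyl-1H-pyrrole-2-carbaldehyde | CCCCCCCCCCCCCCCCCCCCCCCc1cc[nH]c1C=O | target

**Step count**
Total steps: 4 (two convergent one-step branches, the coupling, the deprotection).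
Longest linear sequence: 3 steps (1 → 3 → 7 → 8, or equally 4 → 6 → 7 → 8).

**Steps most likely to fail**

Step 3. The tricosyl radical may be lost to hydrogen abstraction or dimerisation before the aryl nickel species has formed, because insertion into a heteroaryl bromide is slower than into an iodide. Protonation of the aryl nickel intermediate, or its addition to a formyl group of another molecule, may also drain the bromide. The fallback sets out from 1 and 6 and returns at 7, making the same C3–C1' bond by two-electron transmetalation instead of radical capture. Acid 1 would be iododecarboxylated under Suárez conditions (PhI(OAc)2, iodine, cyclohexane, visible light, reflux) to 1-iodotricosane F1. Zinc dust with LiCl in THF at 40 °C would insert into the C–I bond to give tricosylzinc iodide F2. A Negishi coupling of F2 with bromide 6 under PdCl2(dppf) in THF/DMA at 50 °C should then deliver 7, since alkylzinc halides do not add to the aldehyde or the carbamate at that temperature.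

Step 2. The carbamate may be shed by acyl transfer on silica or on standing, because the formyl-flanked pyrrole nitrogen is a good leaving group; the material entering the coupling would then be an ill-defined mixture of protected and free pyrrole. The fallback sets out from 4 and returns at 8, using a sulfonyl group that tolerates chromatography. Deprotonation of 4 with NaH in THF at 0 °C and trapping with p-toluenesulfonyl chloride would give 3-bromo-1-(p-toluenesulfonyl)pyrrole-2-carbaldehyde F3. The coupling of F3 with ester 3 under the conditions of step 3 would give 1-(p-toluenesulfonyl)-3-tricosylpyrrole-2-carbaldehyde F4. Hydrolysis of the sulfonamide with NaOH in THF/MeOH/H2O at rt to 50 °C would release 8.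

Step 1. Activation may stay incomplete because the C24 acid dissolves poorly in cold dichloromethane. Slow interception of the O-acylisourea by the weakly nucleophilic N-hydroxy imide would also allow O-to-N acyl migration to the unreactive N-acylurea. The fallback sets out from 1 and returns at 3 through a separate acyl chloride. Oxalyl chloride with catalytic DMF in toluene/CH2Cl2 at 40 °C would convert 1 into tetracosanoyl chloride F5. After evaporation, F5 would be treated with 2 and Et3N in CH2Cl2 at 0 °C to rt to give 3.

**Further compounds**
F1 | step 3 | 1-iodotricosane | CCCCCCCCCCCCCCCCCCCCCCCI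
F2 | step 3 | tricosylzinc iodide | CCCCCCCCCCCCCCCCCCCCCCC[Zn]I
F3 | step 2 | 3-bromo-1-(p-toluenesulfonyl)pyrrole-2-carbaldehyde | O=Cc1c(Br)ccn1S(=O)(=O)c1ccc(C)cc1
F4 | step 2 | 1-(p-toluenesulfonyl)-3-tricosylpyrrole-2-carbaldehyde | CCCCCCCCCCCCCCCCCCCCCCCc1ccn(S(=O)(=O)c2ccc(C)cc2)c1C=O
F5 | step 1 | tetracosanoyl chloride | CCCCCCCCCCCCCCCCCCCCCCCC(=O)Cl
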